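How much right-handed product could this flask hold within its time, and when would it pass the level asked for?

common to all: gas 79 mM (held)

|  | left-handed substrate | right-handed substrate | catalyst | remark | time |
|---|---|---|---|---|---|
| grey | 0.30 M | 0.30 M | 0.034 mol% | run made earlier |  |
| violet | 0.30 M | 0.30 M | 0.075 mol% | run made earlier |  |
| green | 0.45 M | 0.45 M | 0.05 mol% | run made earlier |  |
| flask | 0.30 M | 0.30 M | 0.05 mol% |  | 20 h |

| run | time / h | right-handed product / % | left-handed product / % | left-handed substrate / % |
|---|---|---|---|---|
| grey | 5.00 | 4 | 13 | 37 |
| grey | 6.00 | 2 | 11 | 36 |
| grey | 10.0 | 8 | 19 | 29 |
| grey | 12.0 | 9 | 23 | 30 |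
| violet | 5.00 | 7 | 18 | 34 |
| violet | 6.00 | 7 | 19 | 29 |
| violet | 10.0 | 11 | 29 | 14 |
| violet | 12.0 | 15 | 35 | 19 |
| green | 5.00 | 6 | 14 | 33 |
| green | 6.00 | 11 | 19 | 34 |
| green | 10.0 | 10 | 28 | 22 |
| green | 12.0 | 16 | 30 | 20 |

(standard deviation of a reading: 2 percentage points)

- catalyst is single-handed; left-handed substrate and right-handed substrate are mirror images of each other, charged as a racemate, each of them at the stated concentration
- at the start none of partner is dissolved
- the analysis behind the earlier runs scatters by 2 percentage points, standard deviation
- steps that have been proposed: partner + catalyst + right-handed substrate -> catalyst + right-handed product; gas <-> partner; partner + catalyst + left-handed substrate -> catalyst + left-handed product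

* the moment within 20 h at which there is most right-handed product
* the amount of right-handed product, in percent of the left-handed substrate and right-handed substrate together charged, at that time
* the first time at which right-handed product reaches 13%, in the same percent

To repeat this run, I watched one thing. In the violet run the right-handed product climbed roughly in a line, with 7% at 5.00 h and 15% at 12.0 h, so I froze its rise per hour. I took the settings in turn. Catalyst came first: the last readings gave 0.00750 /h of the charge per hour for grey and 0.0125 /h for violet. A straight line between their loadings gave, for this flask, the steady slope 0.00945 /h, the fraction of the charge turned into right-handed product each hour, an apparent zero order. By hand, with that catalyst the grey run at 12.0 h came out at 11.3%. Time came next: the grey slope carried to 20 h gave 15.0%. Both together gave 18.9% at the end, and the level asked for at 13.8 h. Each reading scatters by 2 percentage points, so I trusted these no further than that. Substrate strength I left as in grey and violet.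

The forecast said 20.5% at 20 h, and the level at 12 h; it put the peak at the end of the time because the steps hold “no route that consumes right-handed product”. Its figures differ from mine.

The flask gave 19.0% at 20.0 h, and the level at 13.4 h. From the grey run's 8.80%, catalyst alone gave 11.7%, time alone 14.5%, both 19.0%.

    partner + catalyst + right-handed substrate → catalyst + right-handed product (k = 45.2 /M²/min)
    gas ⇌ partner, rate k2*(csat - [partner]) (kL = 0.0172 /min)
    partner + catalyst + left-handed substrate → catalyst + left-handed product (k = 144 /M²/min)

Partner was made 1.04 times as fast as it was used up at 7.02 h, and 1.05 times at 20.0 h. Right-handed product stood at 9.70% at 10.0 h, then gained 9.3 points by 20.0 h.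

For the same flask read at 12 h, the steady slope gives 11.3%; the computed amount is 11.7%.

(The numbers in the tables are calculated with made-up constants.)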